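**Plan**
1. Retrosynthesis: the epoxide is opened to a C11 bromohydrin (a masked epoxide) and then to a C11 ketone; C6–Cl comes from a (6R)-allylic alcohol; the ten-membered ring is cut at C5–C6 (alkenyl iodide + aldehyde); the lactone is cut at C8–C17 (bromopropanoate on O7 + C8 ketone); ring A is then cut at C1–C10 and C11–C12 in one [4+2] step.
2. Enabling feature: in ring A (C1, C10–C14) the oxygens on C14 and C11 are para across the C1–C10 fusion bond and O2 lies beta to C14. So C12=C13–C14(O)=C1 is a 2-silyloxy diene whose enol oxygen can be tied to O2 in a six-membered silylene ring (absent from the target), and C10=C11 is a nitroalkene used as a ketene equivalent.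
3. Forward order: diene 10 (C1–C5, C12–C16) and L-arabinose-derived nitroalkene 16 (C6–C11) give ring A by Diels–Alder reaction; then C14 and C11 are adjusted, the lactone is closed, the ten-membered ring is closed, the epoxide is closed and the chloride is introduced.
4. Stereochemistry: C2 from an Evans aldol; C9 and C7 (and the temporary C8 carbinol) are C2', C4' and C3' of L-arabinose; C1 and C10 arise in the cycloaddition under control of C2 through the silylene ring; C14, C11, C8, C17 and C6 follow from substrate-controlled steps (bulky hydride, equatorial carbenoid addition, Reformatsky ring closure, hydroxyl-directed reduction then SN2 inversion).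

Key step: step 11

Remark: atoms carry briarane numbers (C1 quaternary carbon, C2–C9 around the ten-membered ring, C10 fusion CH, C11–C14 rest of ring A, C15 methyl on C1, C16 exocyclic methylene, C17–C19 lactone carbons, C18 methyl on C17, C20 epoxide CH2). The C11 nitro epimer mixture formed in step 13 is inconsequential because C11 becomes a ketone in step 15.

**Step 1**
Reactants: 1 pent-4-yn-1-ol
Product: 2 4-iodopent-4-en-1-ol
Conditions: NaI, TMSCl, H2O, MeCN, rt
Reagents that add atoms: sodium iodide [Na+].[I-]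
Why: Markovnikov hydroiodination of the terminal alkyne by HI generated in the flask should give the 2-iodo-1-alkene.

**Step 2**
Reactants: 2 4-iodopent-4-en-1-ol
Product: 3 4-iodopent-4-enal
Conditions: Dess–Martin periodinane, pyridine, CH2Cl2, 0 °C to rt
Reagents that add atoms: none
Why: Dess–Martin oxidation of a primary alcohol stops at the aldehyde and leaves the alkenyl iodide alone.

**Step 3**
Reactants: 3 4-iodopent-4-enal, 4 (R)-4-benzyl-3-propanoyl-1,3-oxazolidin-2-one
Product: 6 (R)-4-benzyl-3-[(2R,3S)-3-hydroxy-6-iodo-2-methylhept-6-enoyl]-1,3-oxazolidin-2-one, via Z-boron enolate 5 (not isolated)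
Conditions: Bu2BOTf, i-Pr2NEt, CH2Cl2, −78 to 0 °C; then 3, −78 °C; H2O2, pH 7 buffer, MeOH
Reagents that add atoms: none
Why: Evans syn-aldol reaction through the Z-boron enolate and a closed Zimmerman–Traxler transition state; the (R)-benzyl auxiliary sets the carbinol carbon (future C2) as S, and the alpha-methyl centre is removed later.

**Step 4**
Reactants: 6 aldol adduct
Product: 7 (2R,3S)-3-hydroxy-6-iodo-N-methoxy-N,2-dimethylhept-6-enamide
Conditions: MeNH(OMe)·HCl, AlMe3, CH2Cl2, −10 °C to rt
Reagents that add atoms: N,O-dimethylhydroxylamine hydrochloride CNOC.Cl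
Why: AlMe3-mediated transamination of the imide to the Weinreb amide, assisted by the free beta-hydroxyl, releases the auxiliary.

**Step 5**
Reactants: 7 Weinreb amide
Product: 8 (4R,5S)-5-hydroxy-8-iodo-4-methylnona-1,8-dien-3-one
Conditions: CH2=CHMgBr (3 equiv), THF, −20 to 0 °C; inverse quench into cold aq. HCl
Reagents that add atoms: vinylmagnesium bromide C=C[Mg]Br
Why: Grignard addition to a Weinreb amide stops at the ketone through the chelated tetrahedral intermediate, and the cold acidic inverse quench should prevent conjugate addition of the released amine.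

**Step 6**
Reactants: 8 hydroxy enone
Product: 10 (4S)-2,2-di-tert-butyl-6-ethenyl-4-(3-iodobut-3-en-1-yl)-5-methyl-4H-1,3,2-dioxasiline, via silyl triflate ether 9 (not isolated)
Conditions: t-Bu2Si(OTf)2, 2,6-lutidine, CH2Cl2, −78 °C; then Et3N, 0 °C
Reagents that add atoms: di-tert-butylsilyl bis(trifluoromethanesulfonate) CC(C)(C)[Si](OS(=O)(=O)C(F)(F)F)(OS(=O)(=O)C(F)(F)F)C(C)(C)C
Why: O-silylation of the alcohol followed by intramolecular silyl triflate/amine enol silylation of the ketone (its only alpha-hydrogen is on C1) closes the six-membered silylene ring, which fixes O14 cis to C2 on the C1=C14 enol double bond.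

**Step 7**
Reactants: 11 L-arabinose
Product: 12 3,4-O-isopropylidene-L-arabinopyranose
Conditions: 2,2-dimethoxypropane, p-TsOH (cat.), DMF, rt
Reagents that add atoms: 2,2-dimethoxypropane COC(C)(C)OC
Why: acid-catalysed acetonide formation takes the cis-3,4-diol of the pyranose and leaves O1 and O2 free.

**Step 8**
Reactants: 12 3,4-O-isopropylidene-L-arabinopyranose
Product: 13 1-deoxy-4,5-O-isopropylidene-1-nitro-L-hexitol (L-gluco/L-manno mixture, epimers at C2 of the hexitol)
Conditions: CH3NO2, DBU (cat.), THF, rt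
Reagents that add atoms: nitromethane C[N+](=O)[O-]
Why: Henry (nitroaldol) chain extension on the open-chain aldehyde form of the lactol; the new carbinol centre is removed in step 10.

**Step 9**
Reactants: 13 nitro triol
Product: 14 6-O-(tert-butyldiphenylsilyl) ether of 13
Conditions: TBDPSCl, imidazole, DMF, 0 °C
Reagents that add atoms: tert-butyl(chloro)diphenylsilane CC(C)(C)[Si](Cl)(c1ccccc1)c1ccccc1
Why: the bulky silyl chloride should react at the primary hydroxyl in preference to the two secondary ones.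

**Step 10**
Reactants: 14 silyl ether
Product: 16 (E)-3-O-acetyl-6-O-(tert-butyldiphenylsilyl)-1,2-dideoxy-4,5-O-isopropylidene-1-nitro-L-arabino-hex-1-enitol, via nitro diacetate 15 (not isolated)
Conditions: Ac2O, pyridine, DMAP (cat.), CH2Cl2, 0 °C; then Et3N, rt
Reagents that add atoms: acetic anhydride CC(=O)OC(C)=O
Why: acetylation of both secondary hydroxyls followed by E1cB loss of acetic acid from the beta-nitro acetate (Schmidt–Rutz elimination) gives the E-nitroalkene and leaves the C9 acetate that the target needs.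

**Step 11**
Reactants: 10 silylene-locked diene, 16 nitroalkene
Product: 17 Diels–Alder adduct (ring A cyclohexene with C13=C14 silyl enol ether still bridged to O2 by Si(t-Bu)2, C11 nitro cis to C2, C10 side chain trans to C2)
Conditions: toluene (1.5 M), BHT (cat.), 70 °C, sealed tube
Reagents that add atoms: none
Why: Normal-electron-demand, concerted but asynchronous [4+2] cycloaddition (closest known type: Diels–Alder reaction of a 2-silyloxy-1,3-diene with a nitroalkene used as ketene equivalent), in which the enol carbon C1 bonds to C10, the carbon beta to the nitro group, and C12 bonds to C11, so that the C14 oxygen and the C11 nitro group end para. Ring A (C1, C14, C13, C12, C11, C10) is closed by intermolecular [4+2] annulation, both bonds forming on one face of each partner. C1: the dioxasiline ring fixes C2 cis to O14 (C15 methyl inside) and, to avoid A(1,2) strain with that methyl, holds the C3 chain pseudoaxial, so the nitroalkene should add to the diene face anti to C3, which gives 1S relative to 2S. C10 and the transient C11: the E-nitroalkene should react with the nitro group endo, which places the C9 branch exo, hence trans to C2 and cis to the C15 methyl. The step needs regio-, diene-facial and endo selectivity; these are secured by the enol ether/nitro polarisation, by the silylene-locked C2 centre and by the nitro group, and the L-arabinose-derived C9 centre is matched, since its rotamer with the dioxolane chain anti to the forming C1–C10 bond and H9 eclipsing the double bond exposes the same face.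

**Step 12**
Reactants: 17 Diels–Alder adduct
Product: 18 C14 ketone with free C2 hydroxyl
Conditions: HF·pyridine, pyridine, THF, 0 °C
Reagents that add atoms: none
Why: HF cleaves the silyl enol ether and the silyl ether of the silylene to give the ketone and the alcohol, while the TBDPS ether and the acetonide should survive the buffered reagent at 0 °C.

**Step 13**
Reactants: 18 hydroxy ketone
Product: 19 (14S)-2,14-diol (C11 nitro epimers)
Conditions: LiBH(s-Bu)3 (3.2 equiv), THF, −78 °C; AcOH quench at −78 °C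
Reagents that add atoms: none
Why: the bulky trialkylborohydride attacks the C14 ketone along the equatorial direction and gives the axial alcohol cis to C2; it also deprotonates the hydroxyl and the nitro group (the nitronate is inert to hydride and is re-protonated on quench).

**Step 14**
Reactants: 19 diol
Product: 20 2,9,14-triacetate (C11 nitro epimers)
Conditions: Ac2O, pyridine, DMAP, CH2Cl2, rt to 40 °C
Reagents that add atoms: acetic anhydride CC(=O)OC(C)=O
Why: DMAP-catalysed acetylation of the two hindered secondary alcohols installs the C2 and C14 acetates of the target.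

**Step 15**
Reactants: 20 nitro triacetate
Product: 21 C11 ketone
Conditions: NaNO2, AcOH, DMSO–H2O (20:1), 35 °C
Reagents that add atoms: water O
Why: nitrite-mediated Nef reaction (nitrosation of the nitronate to a pseudonitrole, then hydrolysis) converts the secondary nitro group to the ketone under weakly acidic conditions that acetates, acetonide, silyl ether and alkenyl iodide tolerate.

**Step 16**
Reactants: 21 ketone
Product: 22 (11S)-bromohydrin (C11 axial hydroxyl, equatorial CH2Br)
Conditions: CH2Br2, n-BuLi, THF, −78 °C (n-BuLi added to ketone and CH2Br2); AcOH quench at −78 °C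
Reagents that add atoms: dibromomethane BrCBr
Why: bromomethyllithium made by Br/Li exchange in the presence of the ketone adds to it faster than to the acetates, from the equatorial direction because the axial path is blocked by the syn-axial C1 methyl; the cold quench keeps the bromohydrin, a masked epoxide that survives the acidic steps ahead.

**Step 17**
Reactants: 22 bromohydrin acetonide
Product: 23 7,8-diol
Conditions: TFA–H2O (9:1), CH2Cl2, 0 °C
Reagents that add atoms: none
Why: aqueous acid hydrolyses the dioxolane, while the TBDPS ether, the acetates, the bromohydrin and the alkenyl iodide are stable to it.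

**Step 18**
Reactants: 23 diol
Product: 24 7-O-(2-bromopropanoyl) ester
Conditions: 2-bromopropanoyl bromide (1.1 equiv), pyridine, CH2Cl2, −40 °C
Reagents that add atoms: 2-bromopropanoyl bromide CC(Br)C(Br)=O
Why: kinetic acylation should take the C7 hydroxyl (flanked by a CH2 group) in preference to the C8 hydroxyl (flanked by two branched carbons) and the tertiary C11 hydroxyl.

**Step 19**
Reactants: 24 bromopropanoate
Product: 25 C8 ketone
Conditions: Dess–Martin periodinane, pyridine, CH2Cl2, 0 °C
Reagents that add atoms: none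
Why: Dess–Martin oxidation of the one remaining secondary alcohol; the tertiary alcohol is inert.

**Step 20**
Reactants: 25 alpha-(bromoacyloxy) ketone
Product: 26 (8R,17R)-beta-hydroxy-gamma-lactone
Conditions: Zn dust, TMSCl (cat.), THF, 0 °C to rt; aq. NH4Cl
Reagents that add atoms: none
Why: intramolecular Reformatsky reaction (zinc enolate of the bromo ester adds to the C8 ketone, 5-exo-trig); in the five-membered transition state the bulky C9 branch should sit trans to the C6 substituent on C7, so the hydroxyl ends cis to C6, and the epimerisable C17 methyl should settle anti to C9.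

**Step 21**
Reactants: 26 silyl ether
Product: 27 primary alcohol at C6
Conditions: HF·pyridine, pyridine, THF, rt
Reagents that add atoms: none
Why: HF·pyridine removes the primary TBDPS ether under conditions that the lactone, the tertiary alcohols and the bromohydrin tolerate.

**Step 22**
Reactants: 27 alcohol
Product: 28 C6 aldehyde
Conditions: Dess–Martin periodinane, pyridine, CH2Cl2, 0 °C
Reagents that add atoms: none
Why: Dess–Martin oxidation to the alpha-acyloxy aldehyde, which is used at once.

**Step 23**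
Reactants: 28 iodo aldehyde
Product: 29 ten-membered allylic alcohol (C6 epimers)
Conditions: CrCl2 (10 equiv), NiCl2 (2 mol %), DMSO, 0.002 M, rt
Reagents that add atoms: none
Why: Nozaki–Hiyama–Kishi reaction: the alkenylchromium formed from the 2-iodoalkene adds only to the aldehyde (esters, lactone, alkyl bromide and tertiary hydroxyls are tolerated) and under high dilution should close the C5–C6 bond with the exocyclic methylene in place; both C6 epimers converge in step 24.

**Step 24**
Reactants: 29 allylic alcohols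
Product: 30 C6 enone
Conditions: Dess–Martin periodinane, pyridine, CH2Cl2, 0 °C
Reagents that add atoms: none
Why: oxidation of the allylic alcohol removes the uncontrolled C6 centre.

**Step 25**
Reactants: 30 enone
Product: 31 (6R)-allylic alcohol
Conditions: Me4NBH(OAc)3, AcOH–MeCN (1:1), −30 °C
Reagents that add atoms: none
Why: Evans–Saksena reduction: the C8 hydroxyl binds the triacetoxyborohydride and delivers hydride within a chair transition state to the C6 ketone (1,2-reduction only), which should give the 1,3-anti diol, that is the (6R)-alcohol.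

**Step 26**
Reactants: 31 bromohydrin
Product: 32 11,20-epoxide with (6R)-hydroxyl
Conditions: K2CO3, MeCN, rt
Reagents that add atoms: none
Why: mild base closes the bromohydrin to the spiro epoxide (intramolecular Williamson reaction, 3-exo-tet) with retention at C11.

**Step 27**
Reactants: 32 epoxy alcohol
Product: 33 target CNP0104093.2
Conditions: PPh3, hexachloroacetone, CH2Cl2, −20 to 0 °C
Reagents that add atoms: hexachloroacetone ClC(Cl)(Cl)C(=O)C(Cl)(Cl)Cl
Why: Appel-type chlorination (Magid conditions) should convert the allylic alcohol to the chloride by SN2 with inversion (6R to 6S) and without allylic transposition; the tertiary alcohol, the epoxide and the acetates are untouched.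

**Compound list**
1 | pent-4-yn-1-ol | C#CCCCO | starting material
2 | 4-iodopent-4-en-1-ol | C=C(I)CCCO | intermediate
3 | 4-iodopent-4-enal | C=C(I)CCC=O | intermediate
4 | (R)-4-benzyl-3-propanoyl-1,3-oxazolidin-2-one | CCC(=O)N1[C@H](Cc2ccccc2)COC1=O | starting material
5 | Z-dibutylboron enolate of 4 | C/C=C(/N1[C@H](Cc2ccccc2)COC1=O)OB(CCCC)CCCC | intermediate
6 | (R)-4-benzyl-3-[(2R,3S)-3-hydroxy-6-iodo-2-methylhept-6-enoyl]-1,3-oxazolidin-2-one | C=C(I)CC[C@H](O)[C@@H](C)C(=O)N1[C@H](Cc2ccccc2)COC1=O | intermediate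
7 | (2R,3S)-3-hydroxy-6-iodo-N-methoxy-N,2-dimethylhept-6-enamide | C=C(I)CC[C@H](O)[C@@H](C)C(=O)N(C)OC | intermediate
8 | (4R,5S)-5-hydroxy-8-iodo-4-methylnona-1,8-dien-3-one | C=C(I)CC[C@H](O)[C@@H](C)C(=O)C=C | intermediate
9 | di-tert-butyl(trifluoromethanesulfonyloxy)silyl ether of 8 | C=C(I)CC[C@H](O[Si](OS(=O)(=O)C(F)(F)F)(C(C)(C)C)C(C)(C)C)[C@@H](C)C(=O)C=C | intermediate
10 | (4S)-2,2-di-tert-butyl-6-ethenyl-4-(3-iodobut-3-en-1-yl)-5-methyl-4H-1,3,2-dioxasiline | C=CC1=C(C)[C@H](CCC(I)=C)O[Si](C(C)(C)C)(C(C)(C)C)O1 | intermediate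
11 | L-arabinose (pyranose form) | OC1OC[C@H](O)[C@H](O)[C@H]1O | starting material
12 | 3,4-O-isopropylidene-L-arabinopyranose | OC1OC[C@@H]2OC(C)(C)O[C@@H]2[C@H]1O | intermediate
13 | 1-deoxy-4,5-O-isopropylidene-1-nitro-L-hexitol (C2 epimers) | O=[N+]([O-])CC(O)[C@H](O)[C@H]1OC(C)(C)O[C@H]1CO | intermediate
14 | 6-O-(tert-butyldiphenylsilyl) ether of 13 | O=[N+]([O-])CC(O)[C@H](O)[C@H]1OC(C)(C)O[C@H]1CO[Si](c2ccccc2)(c2ccccc2)C(C)(C)C | intermediate
15 | 2,3-di-O-acetate of 14 | O=[N+]([O-])CC(OC(C)=O)[C@H](OC(C)=O)[C@H]1OC(C)(C)O[C@H]1CO[Si](c2ccccc2)(c2ccccc2)C(C)(C)C | intermediate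
16 | (E)-3-O-acetyl-6-O-(tert-butyldiphenylsilyl)-1,2-dideoxy-4,5-O-isopropylidene-1-nitro-L-arabino-hex-1-enitol | O=[N+]([O-])/C=C/[C@H](OC(C)=O)[C@H]1OC(C)(C)O[C@H]1CO[Si](c2ccccc2)(c2ccccc2)C(C)(C)C | intermediate
17 | Diels–Alder adduct: ring A cyclohexene (C13=C14) with O14 and O2 bridged by Si(t-Bu)2, C1 methyl, C11 nitro cis to C2, C10 chain (9-OAc, 7,8-acetonide, 6-OTBDPS) trans to C2, 3-iodobut-3-enyl on C2 | C=C(I)CC[C@@H]1O[Si](C(C)(C)C)(C(C)(C)C)OC3=CC[C@@H]([N+](=O)[O-])[C@H]([C@H](OC(C)=O)[C@H]5OC(C)(C)O[C@H]5CO[Si](c6ccccc6)(c6ccccc6)C(C)(C)C)[C@@]13C | intermediate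
18 | ring A 14-ketone with free 2-hydroxyl, 11-nitro (equatorial) | C=C(I)CC[C@H](O)[C@@]2(C)C(=O)CC[C@@H]([N+](=O)[O-])[C@@H]2[C@H](OC(C)=O)[C@H]3OC(C)(C)O[C@H]3CO[Si](c4ccccc4)(c4ccccc4)C(C)(C)C | intermediate
19 | (14S)-2,14-diol, 11-nitro (C11 epimers) | C=C(I)CC[C@H](O)[C@@]2(C)[C@@H](O)CCC([N+](=O)[O-])[C@@H]2[C@H](OC(C)=O)[C@H]3OC(C)(C)O[C@H]3CO[Si](c4ccccc4)(c4ccccc4)C(C)(C)C | intermediate
20 | 2,9,14-triacetate, 11-nitro (C11 epimers) | C=C(I)CC[C@H](OC(C)=O)[C@@]2(C)[C@@H](OC(C)=O)CCC([N+](=O)[O-])[C@@H]2[C@H](OC(C)=O)[C@H]3OC(C)(C)O[C@H]3CO[Si](c4ccccc4)(c4ccccc4)C(C)(C)C | intermediate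
21 | 2,9,14-triacetate 11-ketone | C=C(I)CC[C@H](OC(C)=O)[C@@]2(C)[C@@H](OC(C)=O)CCC(=O)[C@@H]2[C@H](OC(C)=O)[C@H]3OC(C)(C)O[C@H]3CO[Si](c4ccccc4)(c4ccccc4)C(C)(C)C | intermediate
22 | (11S)-11-hydroxy-20-bromo compound (bromohydrin), 7,8-acetonide | C=C(I)CC[C@H](OC(C)=O)[C@@]2(C)[C@@H](OC(C)=O)CC[C@@](O)(CBr)[C@@H]2[C@H](OC(C)=O)[C@H]3OC(C)(C)O[C@H]3CO[Si](c4ccccc4)(c4ccccc4)C(C)(C)C | intermediate
23 | bromohydrin 7,8-diol | C=C(I)CC[C@H](OC(C)=O)[C@@]2(C)[C@@H](OC(C)=O)CC[C@@](O)(CBr)[C@@H]2[C@H](OC(C)=O)[C@@H](O)[C@@H](O)CO[Si](c3ccccc3)(c3ccccc3)C(C)(C)C | intermediate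
24 | 7-O-(2-bromopropanoyl) 8-alcohol | C=C(I)CC[C@H](OC(C)=O)[C@@]2(C)[C@@H](OC(C)=O)CC[C@@](O)(CBr)[C@@H]2[C@H](OC(C)=O)[C@@H](O)[C@@H](OC(=O)C(C)Br)CO[Si](c3ccccc3)(c3ccccc3)C(C)(C)C | intermediate
25 | 7-O-(2-bromopropanoyl) 8-ketone | C=C(I)CC[C@H](OC(C)=O)[C@@]2(C)[C@@H](OC(C)=O)CC[C@@](O)(CBr)[C@@H]2[C@H](OC(C)=O)C(=O)[C@@H](OC(=O)C(C)Br)CO[Si](c3ccccc3)(c3ccccc3)C(C)(C)C | intermediate
26 | (8R,17R)-8-hydroxy lactone, 6-OTBDPS | C=C(I)CC[C@H](OC(C)=O)[C@@]2(C)[C@@H](OC(C)=O)CC[C@@](O)(CBr)[C@@H]2[C@H](OC(C)=O)[C@]2(O)[C@@H](C)C(=O)O[C@H]2CO[Si](c3ccccc3)(c3ccccc3)C(C)(C)C | intermediate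
27 | hydroxy lactone, C6 primary alcohol | C=C(I)CC[C@H](OC(C)=O)[C@@]2(C)[C@@H](OC(C)=O)CC[C@@](O)(CBr)[C@@H]2[C@H](OC(C)=O)[C@]2(O)[C@@H](C)C(=O)O[C@H]2CO | intermediate
28 | hydroxy lactone, C6 aldehyde | C=C(I)CC[C@H](OC(C)=O)[C@@]2(C)[C@@H](OC(C)=O)CC[C@@](O)(CBr)[C@@H]2[C@H](OC(C)=O)[C@]2(O)[C@@H](C)C(=O)O[C@H]2C=O | intermediate
29 | macrocyclic 5(16)-en-6-ol (C6 epimers), bromohydrin | C=C1CC[C@H](OC(C)=O)[C@@]2(C)[C@@H](OC(C)=O)CC[C@@](O)(CBr)[C@@H]2[C@H](OC(C)=O)[C@]2(O)[C@@H](C)C(=O)O[C@H]2C1O | intermediate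
30 | macrocyclic 5(16)-en-6-one, bromohydrin | C=C1CC[C@H](OC(C)=O)[C@@]2(C)[C@@H](OC(C)=O)CC[C@@](O)(CBr)[C@@H]2[C@H](OC(C)=O)[C@]2(O)[C@@H](C)C(=O)O[C@H]2C1=O | intermediate
31 | macrocyclic (6R)-5(16)-en-6-ol, bromohydrin | C=C1CC[C@H](OC(C)=O)[C@@]2(C)[C@@H](OC(C)=O)CC[C@@](O)(CBr)[C@@H]2[C@H](OC(C)=O)[C@]2(O)[C@@H](C)C(=O)O[C@H]2[C@@H]1O | intermediate
32 | (6R)-6-hydroxy 11,20-epoxide | C=C1CC[C@H](OC(C)=O)[C@@]2(C)[C@@H](OC(C)=O)CC[C@@]3(CO3)[C@@H]2[C@H](OC(C)=O)[C@]2(O)[C@@H](C)C(=O)O[C@H]2[C@@H]1O | intermediate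
33 | CNP0104093.2 | C=C1CC[C@H](OC(C)=O)[C@@]2(C)[C@@H](OC(C)=O)CC[C@@]3(CO3)[C@@H]2[C@H](OC(C)=O)[C@]2(O)[C@@H](C)C(=O)O[C@H]2[C@H]1Cl | target

**Step count**
Total steps: 27. Longest linear sequence: 23 steps (steps 1–6 and 11–27).

**Steps most likely to fail, with fallbacks**

Step 11. The bimolecular cycloaddition joins a diene with a fully substituted terminus to a beta-branched nitroalkene; it may be too slow, divert to the inverse-demand hetero-Diels–Alder path (cyclic nitronate), or lose endo selectivity. Fallback: the two bonds are made one after the other. Diene 10 and nitroalkene 16 are joined by a SnCl4-promoted Mukaiyama–Michael addition (CH2Cl2, −78 °C, HF·pyridine work-up), which forms C1–C10 and gives the open-chain nitro enone F1. DBU (cat.) in MeCN then closes C11–C12 by intramolecular nitro-Michael addition (6-endo-trig) to give 18, where the route resumes.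

Step 23. Ring closure to the ten-membered ring may be slow, so that oligomerisation or epimerisation of the alpha-acyloxy aldehyde at C7 competes. Fallback: the ring is closed by acyl cross-coupling instead of carbonyl addition. Aldehyde 28 is oxidised (NaClO2, NaH2PO4, 2-methylbut-2-ene) to the carboxylic acid F2. Me3SnSnMe3 with Pd(PPh3)4 exchanges iodide for tin to give the alkenylstannane acid F3. 1-Chloro-N,N,2-trimethylprop-1-en-1-amine converts it to the acid chloride F4, which is cyclised under high dilution with Pd2(dba)3 and tri(2-furyl)phosphine (intramolecular Stille acylation) to enone 30, where the route resumes.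

Step 16. The organolithium may attack the acetates, or enolise the beta-acetoxy ketone toward C10 with loss of acetate. Fallback: ketone 21 is treated with dimethylsulfoxonium methylide (Me3S(O)I, NaH, DMSO), which also delivers CH2 equatorially and gives the spiro epoxide F5. LiBr and AcOH in THF then open the epoxide at its CH2 terminus to give bromohydrin 22, where the route resumes.

**Further compounds**
F1 | step 11 | open-chain Michael adduct (C1–C10 formed; C14 vinyl ketone, C11 nitromethyl, free 2-hydroxyl) | C=C(I)CC[C@H](O)[C@@](C)(C(=O)C=C)[C@H](C[N+](=O)[O-])[C@H](OC(C)=O)[C@H]1OC(C)(C)O[C@H]1CO[Si](c2ccccc2)(c2ccccc2)C(C)(C)C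
F2 | step 23 | C6 carboxylic acid of 28 | C=C(I)CC[C@H](OC(C)=O)[C@@]2(C)[C@@H](OC(C)=O)CC[C@@](O)(CBr)[C@@H]2[C@H](OC(C)=O)[C@]2(O)[C@@H](C)C(=O)O[C@H]2C(O)=O
F3 | step 23 | alkenyl(trimethyl)stannane carboxylic acid | C=C([Sn](C)(C)C)CC[C@H](OC(C)=O)[C@@]2(C)[C@@H](OC(C)=O)CC[C@@](O)(CBr)[C@@H]2[C@H](OC(C)=O)[C@]2(O)[C@@H](C)C(=O)O[C@H]2C(O)=O
F4 | step 23 | alkenyl(trimethyl)stannane acid chloride | C=C([Sn](C)(C)C)CC[C@H](OC(C)=O)[C@@]2(C)[C@@H](OC(C)=O)CC[C@@](O)(CBr)[C@@H]2[C@H](OC(C)=O)[C@]2(O)[C@@H](C)C(=O)O[C@H]2C(Cl)=O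
F5 | step 16 | 11,20-epoxide of the 7,8-acetonide series | C=C(I)CC[C@H](OC(C)=O)[C@@]2(C)[C@@H](OC(C)=O)CC[C@@]3(CO3)[C@@H]2[C@H](OC(C)=O)[C@H]3OC(C)(C)O[C@H]3CO[Si](c4ccccc4)(c4ccccc4)C(C)(C)C
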